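Ring A is numbered as in the target throughout the discussion: C1 carbonyl, C2 amide-bearing, C3 vinylic CH, C4 carbinol, C5 and C6 oxirane carbons. The systematic names in the steps use bicyclic numbering instead.

## Analysis of the target

- **Ring system and chains.** Ring A is a cyclohex-2-enone fused at C5–C6 to oxirane ring B. The nitrogen on C2 carries a (2E,4E,6R)-4,6-dimethyldeca-2,4-dienoyl chain (C1′–C10′). C4 carries an all-E triene (C7–C12) ending in amide carbonyl C13. The nitrogen of that amide sits on C2″ of ring C, a 2-amino-3-hydroxycyclopent-2-enone.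
- **Stereocentres.** There are four. C4 (S), C5 (R) and C6 (S) are contiguous, with the C4 hydroxyl on the same face as the epoxide oxygen. C6′ (R) is remote and has to be set independently.
- **Sensitive groups.** The epoxy enone is sensitive to bases and nucleophiles. The C4 alcohol is tertiary and doubly allylic and can ionise. The triene is sensitive to light and acid. The enol of ring C is about as acidic as a carboxylic acid and chelates metals.
- **Difficulty.** Two amide-terminated halves must be joined through a geometrically pure triene, one absolute and two relative configurations must be controlled on ring A, and ring C burdens every metal-mediated step that follows its introduction.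
- **Feature carrying the strategy.** Ring C is a cyclised 5-aminolevulinate. C2″ is the amino-bearing carbon 5, the neighbouring carbonyl carbon C1″ is the former carboxyl carbon 1, C3″ is the former ketone carbon 4, and C4″/C5″ are the former carbons 3 and 2. Forming the single bond C1″–C2″ from a neutral open-chain keto ester closes ring C.

## Retrosynthetic reasoning

**23 from 22.** The last operation only removes protecting groups: the C1 carbonyl is carried as a dimethyl ketal and the C4 hydroxyl as a triethylsilyl ether. The ketal is kept to the end deliberately. With it, ring A presents no enone to the strong base of the ring closure, so chemoselectivity in that step is not left to chance.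

**22 from 21.** Ring C is opened at C1″–C2″. This is the only bond of ring C whose cleavage leaves an ordinary ketone and a methyl ester, both neutral and inert to palladium. Cutting the amide N–C13 bond instead would require the free vinylogous acid to be carried through the fragment coupling. The forward reaction must make the enolate of the amide-flanked methylene of 21 acylate at carbon with the ester four atoms away.

**21 from 15 and 20.** The triene is cut at the C8–C9 single bond between two sp2 carbons. This divides the molecule into halves of similar size, each with one amide and defined E-alkenes. The forward reaction is a Stille coupling of vinylstannane 15 with dienyl iodide 20, which transfers both geometries unchanged.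

**20 from 18 and 19; 18 from 17; 17 from 16.** The amide bond of 20 is cut to acid 18 and the amine salt 19, which brings in all five carbons of ring C. The iodoalkene of 18 goes back to the aldehyde of 16 through ester 17 by a one-carbon iodo-olefination.

**15 from 13 (through 14).** The C4–C7 bond is cut. A metallated vinylstannane adds to the C4 ketone of 13, forming the quaternary carbinol and installing the coupling handle in one operation. Attack anti to the oxirane places the new C4 oxygen syn to it, and alkoxide 14 is silylated in the same flask.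

**13 from 12.** The epoxide oxygen is removed. Of the two ring alkenes of 12, only C5=C6 is an electrophilic enone, because C2=C3 is an enaminone. The forward nucleophilic epoxidation therefore needs control of face only, not of site.

**12 from 11.** Ring A is traced to an aromatic ring. Oxidative dearomatisation of the 2,5-dimethoxyanilide 11 delivers the ketal, the ketone and the nitrogen at C2 together, so no amination of ring A is ever needed.

**11 from 7 and 10; 10 from 8 and 9.** The C2′=C3′ alkene is cut by a phosphonate olefination that brings the anilide with it. Phosphonate 10 comes from aniline 8 and acid 9.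

**7 from 5 (through 6); 5 from 4; 4 from 3; 3 from 1 and 2.** The trisubstituted C4′=C5′ alkene is cut by a Wittig reaction of aldehyde 6. The C6′ methyl group is cut back to an auxiliary-controlled enolate methylation of imide 3, assembled from oxazolidinone 1 and acid chloride 2.

## Alternatives that were turned down

**Alternative 1:** The two syn oxygens are traced to endoperoxide A1, formed by [4+2] addition of singlet oxygen to the enantiopure silyloxy diene A2 on the face away from the silyloxy group.
- *For it:* both oxygens come from one O2 molecule on one face, so the syn relation between the C4 oxygen and the oxirane follows from the mechanism. The absolute configuration comes from a resolved carbinol and not from catalyst control. On these two points it is stronger than the chosen route, which relies on a face-selective addition and an enantioselective epoxidation.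
- *Against it:* A2 is a cyclohexadienyl silyl ether that aromatises readily by loss of silanol. Its directing group is homoallylic to the reacting termini, so the face bias is modest. The electron-poor enyne diene invites ene reactions. After A1, the peroxide must be isomerised to two oxiranes, one of them opened by base, and the directing carbinol oxidised to the C1 ketone, which destroys the stereocentre that gave the control.
- *Comparison:* nitrogen at C2 would still have to be introduced on an epoxy enone, and ring C and both chains remain unsolved. The chosen route reaches the full stereotriad in three steps from an anilide that already carries nitrogen, and concentrates its risk in one late step.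

**Alternative 2:** The stereotriad is traced to epoxyquinol A3, formed from the achiral para-quinol A4 by epoxidation with tert-butyl hydroperoxide under a chiral cinchonidinium phase-transfer cation, on the hydroxyl face of one of two enantiotopic enones.
- *For it:* one catalytic step sets C4, C5 and C6, and the tertiary carbinol is already in place, so no organolithium has to add to an amide-bearing ketone. In step count to the stereotriad it is at least equal to the chosen route, and it is more elegant.
- *Against it:* the catalyst must choose between two identical enones and one face at the same time, and the remaining enone of A3 can be epoxidised again. A3 has no nitrogen, so C2 needs α-halogenation and a metal-catalysed amidation on a base-sensitive epoxy enone with a free tertiary alcohol. The silyl alkyne needs deprotection and a regioselective hydrostannylation.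
- *Comparison:* in the chosen route the second alkene is an enaminone, so mono-epoxidation is built in, and nitrogen arrives with the arene. The gain of alternative 2 at the front is spent on three or four delicate steps afterwards.

**Alternative 3:** Ring A is traced to the shikimate-derived diol A5, formed by OsO4-catalysed dihydroxylation of the protected methyl shikimate A6 on the face opposite the acetonide.
- *For it:* the absolute configuration is purchased and the facial outcome follows from the acetonide, so no enantioselective step is needed. On stereochemical certainty it is the strongest of all four plans.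
- *Against it:* the conjugated alkene of A6 is electron-poor and slow to dihydroxylate. After A5 four oxygenated carbons must be differentiated: one diol becomes the oxirane, one acetonide oxygen becomes the C1 ketone, the silyloxy carbon must become the nitrogen-bearing C2 of an enamide, and the ester must be reduced and extended. That is a long sequence of protecting-group and oxidation-state changes.
- *Comparison:* it is longer by roughly ten steps to an intermediate equivalent to 15. The chosen route accepts reliance on catalyst control in exchange for that brevity.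

Key step: step 14

Assumption: the cinchonine-derived salt is taken to deliver the (1R,6S) epoxide 13 in step 8; if the sense of induction is the opposite, its pseudoenantiomer N-benzylcinchonidinium chloride is used with no other change.

## Route

Step 1
Reactants: 1 (R)-4-benzyloxazolidin-2-one; 2 hexanoyl chloride
Product: 3 (R)-4-benzyl-3-hexanoyloxazolidin-2-one
Conditions: n-BuLi, THF, −78 °C; then 2, −78 → 0 °C
Reagents that add atoms: none
Why: N-acylation of the lithiated oxazolidinone by the acid chloride, the standard preparation of an Evans imide.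

Step 2
Reactants: 3 (R)-4-benzyl-3-hexanoyloxazolidin-2-one
Product: 4 (R)-4-benzyl-3-[(R)-2-methylhexanoyl]oxazolidin-2-one
Conditions: NaN(SiMe3)2, THF, −78 °C; MeI, −78 → −40 °C
Reagents that add atoms: iodomethane, CI
Why: Evans asymmetric alkylation; the chelated Z-enolate is methylated on the face away from the benzyl group, which with the (R)-auxiliary sets the (R) centre that becomes C6′.

Step 3
Reactants: 4 (R)-4-benzyl-3-[(R)-2-methylhexanoyl]oxazolidin-2-one
Product: 5 (R)-2-methylhexan-1-ol
Conditions: LiBH4, H2O (1 equiv), Et2O, 0 °C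
Reagents that add atoms: none
Why: Reductive cleavage of the imide at the exocyclic carbonyl gives the primary alcohol without touching the stereocentre and returns the auxiliary.

Step 4
Reactants: 5 (R)-2-methylhexan-1-ol
Product: 7 (2E,4R)-2,4-dimethyloct-2-enal, via (R)-2-methylhexanal 6 (not isolated)
Conditions: (COCl)2, DMSO, Et3N, CH2Cl2, −78 → 0 °C; quick cold aqueous wash; then Ph3P=C(Me)CHO, toluene, 80 °C
Reagents that add atoms: 2-(triphenylphosphoranylidene)propanal, CC(C=O)=P(c1ccccc1)(c1ccccc1)c1ccccc1
Why: Swern oxidation followed by Wittig olefination with a formyl-stabilised ylide, which should give the E-trisubstituted alkene; the α-branched aldehyde is used at once and unpurified to limit epimerisation.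

Step 5
Reactants: 8 2,5-dimethoxyaniline; 9 (diethoxyphosphoryl)acetic acid
Product: 10 diethyl {2-[(2,5-dimethoxyphenyl)amino]-2-oxoethyl}phosphonate
Conditions: EDC·HCl, DMAP (cat.), CH2Cl2, 0 → 23 °C
Reagents that add atoms: none
Why: Carbodiimide amide coupling of an electron-rich aniline with a simple carboxylic acid.

Step 6
Reactants: 7 (2E,4R)-2,4-dimethyloct-2-enal; 10 diethyl {2-[(2,5-dimethoxyphenyl)amino]-2-oxoethyl}phosphonate
Product: 11 (2E,4E,6R)-N-(2,5-dimethoxyphenyl)-4,6-dimethyldeca-2,4-dienamide
Conditions: LiCl, DBU, MeCN, 0 → 23 °C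
Reagents that add atoms: none
Why: Horner–Wadsworth–Emmons olefination under Masamune–Roush conditions should give the E-alkene; the mild amine base avoids γ-deprotonation of the enal, which would endanger the C6′ centre.

Step 7
Reactants: 11 (2E,4E,6R)-N-(2,5-dimethoxyphenyl)-4,6-dimethyldeca-2,4-dienamide
Product: 12 (2E,4E,6R)-N-(6,6-dimethoxy-3-oxocyclohexa-1,4-dien-1-yl)-4,6-dimethyldeca-2,4-dienamide
Conditions: PhI(OAc)2, MeOH, 0 → 23 °C; aqueous NaHCO3
Reagents that add atoms: methanol, CO
Why: Oxidative dearomatisation of a hydroquinone dimethyl ether by the trivalent iodine reagent in methanol gives the quinone monoketal. The ketal should remain at the carbon next to nitrogen because the free carbonyl is then stabilised as a vinylogous imide.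

Step 8
Reactants: 12 (2E,4E,6R)-N-(6,6-dimethoxy-3-oxocyclohexa-1,4-dien-1-yl)-4,6-dimethyldeca-2,4-dienamide
Product: 13 (2E,4E,6R)-N-[(1R,6S)-5,5-dimethoxy-2-oxo-7-oxabicyclo[4.1.0]hept-3-en-4-yl]-4,6-dimethyldeca-2,4-dienamide
Conditions: t-BuOOH, aq. NaOH, N-benzylcinchoninium chloride (10 mol %), toluene, 23 °C
Reagents that add atoms: tert-butyl hydroperoxide, CC(C)(C)OO
Why: Weitz–Scheffer nucleophilic epoxidation under chiral phase-transfer catalysis; only the unsubstituted enone alkene is electrophilic, and the chiral ammonium–peroxide ion pair selects the face, setting C5 and C6 of the target together.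

Step 9
Reactants: 13 (2E,4E,6R)-N-[(1R,6S)-5,5-dimethoxy-2-oxo-7-oxabicyclo[4.1.0]hept-3-en-4-yl]-4,6-dimethyldeca-2,4-dienamide
Product: 15 (2E,4E,6R)-N-[(1S,5R,6R)-2,2-dimethoxy-5-[(E)-2-(tributylstannyl)ethenyl]-5-[(triethylsilyl)oxy]-7-oxabicyclo[4.1.0]hept-3-en-3-yl]-4,6-dimethyldeca-2,4-dienamide, via dilithium alkoxide of the adduct 14 (not isolated)
Conditions: (E)-Bu3SnCH=CHSnBu3, n-BuLi, THF, −78 °C; then 13 (vinyllithium in 3-fold excess), −78 °C; then Et3SiOTf, −78 → −40 °C; aqueous NaHCO3
Reagents that add atoms: (E)-1,2-bis(tributylstannyl)ethene, CCCC[Sn](CCCC)(CCCC)/C=C/[Sn](CCCC)(CCCC)CCCC; triethylsilyl trifluoromethanesulfonate, CC[Si](CC)(CC)OS(=O)(=O)C(F)(F)F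
Why: Tin–lithium exchange gives the E-stannylvinyllithium, which adds 1,2 to the ketone after the amide N–H has consumed one equivalent. Attack anti to the oxirane oxygen sets C4 with its oxygen syn to the epoxide, and the alkoxide is silylated in the flask under basic conditions that spare the ketal.

Step 10
Reactants: 16 ethyl (E)-4-oxobut-2-enoate
Product: 17 ethyl (2E,4E)-5-iodopenta-2,4-dienoate
Conditions: CrCl2, CHI3, THF, 0 °C
Reagents that add atoms: iodoform, IC(I)I
Why: Takai olefination; the geminal dichromium species formed from divalent chromium and iodoform converts the aldehyde into the E-iodoalkene and leaves the ester alone. Any 4Z isomer should be removable when acid 18 is crystallised.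

Step 11
Reactants: 17 ethyl (2E,4E)-5-iodopenta-2,4-dienoate
Product: 18 (2E,4E)-5-iodopenta-2,4-dienoic acid
Conditions: LiOH, THF–H2O, 0 → 23 °C; then 1 M HCl
Reagents that add atoms: lithium hydroxide, [Li+].[OH-]
Why: Ester saponification; the iodo-diene is stable to cold aqueous hydroxide.

Step 12
Reactants: 18 (2E,4E)-5-iodopenta-2,4-dienoic acid; 19 methyl 5-aminolevulinate hydrochloride
Product: 20 methyl 5-{[(2E,4E)-5-iodopenta-2,4-dienoyl]amino}-4-oxopentanoate
Conditions: EDC·HCl, HOBt, N-methylmorpholine (added last, slowly), CH2Cl2–DMF, 0 °C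
Reagents that add atoms: none
Why: Carbodiimide amide coupling; the amine is released from its salt only in the presence of the activated acid, so N-acylation should outrun self-condensation of the free amino ketone.

Step 13
Reactants: 15 (2E,4E,6R)-N-[(1S,5R,6R)-2,2-dimethoxy-5-[(E)-2-(tributylstannyl)ethenyl]-5-[(triethylsilyl)oxy]-7-oxabicyclo[4.1.0]hept-3-en-3-yl]-4,6-dimethyldeca-2,4-dienamide; 20 methyl 5-{[(2E,4E)-5-iodopenta-2,4-dienoyl]amino}-4-oxopentanoate
Product: 21 (2E,4E,6R)-N-[(1S,5S,6R)-2,2-dimethoxy-5-[(1E,3E,5E)-7-[(5-methoxy-2,5-dioxopentyl)amino]-7-oxohepta-1,3,5-trien-1-yl]-5-[(triethylsilyl)oxy]-7-oxabicyclo[4.1.0]hept-3-en-3-yl]-4,6-dimethyldeca-2,4-dienamide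
Conditions: Pd2(dba)3 (5 mol %), AsPh3 (20 mol %), DMF, 23 °C, dark
Reagents that add atoms: none
Why: Stille coupling of a vinylstannane with a vinyl iodide on zerovalent palladium, with retention of both alkene geometries; the neutral conditions should spare the epoxide, ketal, silyl ether and keto ester.

Step 14
Reactants: 21 (2E,4E,6R)-N-[(1S,5S,6R)-2,2-dimethoxy-5-[(1E,3E,5E)-7-[(5-methoxy-2,5-dioxopentyl)amino]-7-oxohepta-1,3,5-trien-1-yl]-5-[(triethylsilyl)oxy]-7-oxabicyclo[4.1.0]hept-3-en-3-yl]-4,6-dimethyldeca-2,4-dienamide
Product: 22 (2E,4E,6R)-N-[(1S,5S,6R)-5-[(1E,3E,5E)-7-[(2-hydroxy-5-oxocyclopent-1-en-1-yl)amino]-7-oxohepta-1,3,5-trien-1-yl]-2,2-dimethoxy-5-[(triethylsilyl)oxy]-7-oxabicyclo[4.1.0]hept-3-en-3-yl]-4,6-dimethyldeca-2,4-dienamide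
Conditions: KN(SiMe3)2 (4.5 equiv), THF (0.005 M), −78 → 23 °C; AcOH, −78 °C
Reagents that add atoms: none
Why: Intramolecular Claisen (Dieckmann-type) acylation: the base first removes the two amide N–H protons and then enolises the ketone; the enolate at the amide-flanked methylene (aminolevulinate carbon 5) adds to the ester carbonyl (carbon 1), methoxide leaves, and the 2-acylaminocyclopentane-1,3-dione is deprotonated at once to its delocalised enolate, which makes the sequence irreversible and gives the enol on acidification. The closest known reaction type is the base-induced cyclisation of 4-oxoalkanoate esters to 2-substituted cyclopentane-1,3-diones; the acylamino-substituted case on an intermediate of this size extends it without a close analogue. Ring C closes in the 5-(enolendo)-exo-trig mode, the less favourable geometry for C-acylation of an enolate, which is why the mixture is warmed; O-acylation and enolisation on the other side of the ketone are reversible and lead to no stable product. No stereocentre is formed, and C4, C5, C6 and C6′ carry no hydrogen acidic enough for this base once the amides are deprotonated. The regiochemistry is fixed by ring size, because the other α-carbon of the ketone could only close a three-membered ring. The selectivity needed is acylation at carbon with ring A left intact: the C1 dimethyl ketal and the C4 silyl ether leave ring A no carbonyl group other than a deprotonated amide, and high dilution suppresses intermolecular condensation.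

Step 15
Reactants: 22 (2E,4E,6R)-N-[(1S,5S,6R)-5-[(1E,3E,5E)-7-[(2-hydroxy-5-oxocyclopent-1-en-1-yl)amino]-7-oxohepta-1,3,5-trien-1-yl]-2,2-dimethoxy-5-[(triethylsilyl)oxy]-7-oxabicyclo[4.1.0]hept-3-en-3-yl]-4,6-dimethyldeca-2,4-dienamide
Product: 23 (2E,4E,6R)-N-[(1S,5S,6R)-5-hydroxy-5-[(1E,3E,5E)-7-[(2-hydroxy-5-oxocyclopent-1-en-1-yl)amino]-7-oxohepta-1,3,5-trien-1-yl]-2-oxo-7-oxabicyclo[4.1.0]hept-3-en-3-yl]-4,6-dimethyldeca-2,4-dienamide (CNP0262080.2)
Conditions: 48% aq. HF, MeCN, 0 → 23 °C; pH 5 buffer
Reagents that add atoms: water, O
Why: Fluoride cleaves the Si–O bond and the same mildly acidic aqueous medium hydrolyses the dimethyl ketal to the C1 ketone, so one operation should remove both protecting groups without touching the stereocentres.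

## Compound list

1 | (R)-4-benzyloxazolidin-2-one | O=C1N[C@H](Cc2ccccc2)CO1 | starting material
2 | hexanoyl chloride | CCCCCC(Cl)=O | starting material
3 | (R)-4-benzyl-3-hexanoyloxazolidin-2-one | CCCCCC(=O)N1[C@H](Cc2ccccc2)COC1=O | intermediate
4 | (R)-4-benzyl-3-[(R)-2-methylhexanoyl]oxazolidin-2-one | CCCC[C@@H](C)C(=O)N1[C@H](Cc2ccccc2)COC1=O | intermediate
5 | (R)-2-methylhexan-1-ol | CCCC[C@@H](C)CO | intermediate
6 | (R)-2-methylhexanal | CCCC[C@@H](C)C=O | intermediate
7 | (2E,4R)-2,4-dimethyloct-2-enal | CCCC[C@@H](C)/C=C(C)/C=O | intermediate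
8 | 2,5-dimethoxyaniline | COc1ccc(OC)c(N)c1 | starting material
9 | (diethoxyphosphoryl)acetic acid | CCOP(=O)(OCC)CC(=O)O | starting material
10 | diethyl {2-[(2,5-dimethoxyphenyl)amino]-2-oxoethyl}phosphonate | CCOP(=O)(OCC)CC(=O)Nc1cc(OC)ccc1OC | intermediate
11 | (2E,4E,6R)-N-(2,5-dimethoxyphenyl)-4,6-dimethyldeca-2,4-dienamide | CCCC[C@@H](C)/C=C(C)/C=C/C(=O)Nc1cc(OC)ccc1OC | intermediate
12 | (2E,4E,6R)-N-(6,6-dimethoxy-3-oxocyclohexa-1,4-dien-1-yl)-4,6-dimethyldeca-2,4-dienamide | CCCC[C@@H](C)/C=C(C)/C=C/C(=O)NC1=CC(=O)C=CC1(OC)OC | intermediate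
13 | (2E,4E,6R)-N-[(1R,6S)-5,5-dimethoxy-2-oxo-7-oxabicyclo[4.1.0]hept-3-en-4-yl]-4,6-dimethyldeca-2,4-dienamide | CCCC[C@@H](C)/C=C(C)/C=C/C(=O)NC1=CC(=O)[C@@H]2O[C@@H]2C1(OC)OC | intermediate
14 | dilithium salt (N-lithio amide, O-lithio alkoxide) of (2E,4E,6R)-N-[(1S,5R,6R)-5-hydroxy-2,2-dimethoxy-5-[(E)-2-(tributylstannyl)ethenyl]-7-oxabicyclo[4.1.0]hept-3-en-3-yl]-4,6-dimethyldeca-2,4-dienamide | CCCC[C@@H](C)/C=C(C)/C=C/C(=O)N([Li])C1=C[C@@](O[Li])(/C=C/[Sn](CCCC)(CCCC)CCCC)[C@@H]2O[C@@H]2C1(OC)OC | intermediate
15 | (2E,4E,6R)-N-[(1S,5R,6R)-2,2-dimethoxy-5-[(E)-2-(tributylstannyl)ethenyl]-5-[(triethylsilyl)oxy]-7-oxabicyclo[4.1.0]hept-3-en-3-yl]-4,6-dimethyldeca-2,4-dienamide | CCCC[C@@H](C)/C=C(C)/C=C/C(=O)NC1=C[C@@](O[Si](CC)(CC)CC)(/C=C/[Sn](CCCC)(CCCC)CCCC)[C@@H]2O[C@@H]2C1(OC)OC | intermediate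
16 | ethyl (E)-4-oxobut-2-enoate | CCOC(=O)/C=C/C=O | starting material
17 | ethyl (2E,4E)-5-iodopenta-2,4-dienoate | CCOC(=O)/C=C/C=C/I | intermediate
18 | (2E,4E)-5-iodopenta-2,4-dienoic acid | OC(=O)/C=C/C=C/I | intermediate
19 | methyl 5-aminolevulinate hydrochloride (methyl 5-amino-4-oxopentanoate hydrochloride) | COC(=O)CCC(=O)CN.Cl | starting material
20 | methyl 5-{[(2E,4E)-5-iodopenta-2,4-dienoyl]amino}-4-oxopentanoate | COC(=O)CCC(=O)CNC(=O)/C=C/C=C/I | intermediate
21 | (2E,4E,6R)-N-[(1S,5S,6R)-2,2-dimethoxy-5-[(1E,3E,5E)-7-[(5-methoxy-2,5-dioxopentyl)amino]-7-oxohepta-1,3,5-trien-1-yl]-5-[(triethylsilyl)oxy]-7-oxabicyclo[4.1.0]hept-3-en-3-yl]-4,6-dimethyldeca-2,4-dienamide | CCCC[C@@H](C)/C=C(C)/C=C/C(=O)NC1=C[C@@](O[Si](CC)(CC)CC)(/C=C/C=C/C=C/C(=O)NCC(=O)CCC(=O)OC)[C@@H]2O[C@@H]2C1(OC)OC | intermediate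
22 | (2E,4E,6R)-N-[(1S,5S,6R)-5-[(1E,3E,5E)-7-[(2-hydroxy-5-oxocyclopent-1-en-1-yl)amino]-7-oxohepta-1,3,5-trien-1-yl]-2,2-dimethoxy-5-[(triethylsilyl)oxy]-7-oxabicyclo[4.1.0]hept-3-en-3-yl]-4,6-dimethyldeca-2,4-dienamide | CCCC[C@@H](C)/C=C(C)/C=C/C(=O)NC1=C[C@@](O[Si](CC)(CC)CC)(/C=C/C=C/C=C/C(=O)NC2=C(O)CCC2=O)[C@@H]2O[C@@H]2C1(OC)OC | intermediate
23 | (2E,4E,6R)-N-[(1S,5S,6R)-5-hydroxy-5-[(1E,3E,5E)-7-[(2-hydroxy-5-oxocyclopent-1-en-1-yl)amino]-7-oxohepta-1,3,5-trien-1-yl]-2-oxo-7-oxabicyclo[4.1.0]hept-3-en-3-yl]-4,6-dimethyldeca-2,4-dienamide | CCCC[C@@H](C)/C=C(C)/C=C/C(=O)NC1=C[C@@](O)(/C=C/C=C/C=C/C(=O)NC2=C(O)CCC2=O)[C@@H]2O[C@@H]2C1=O | target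

## Step count and least certain steps

Total step count: 15. Longest linear sequence: 11 steps (1, 2, 3, 4, 6, 7, 8, 9, 13, 14, 15).

**Step 14 (key step).**
- *What may go wrong:* The deprotonated neighbouring amide nitrogen may acylate at the ester instead of the carbon enolate. That six-membered imide can be cleaved by the liberated methoxide at the trienoyl carbonyl, which would cut off the acyl chain. Alternatively there may be no closure at all: the amidate lowers the acidity of the methylene, the closure geometry is the unfavourable one, and the polyene may degrade at the temperature required.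
- *Fallback:* Ring C is brought in ready-made. Cyclopentane-1,3-dione is coupled with benzenediazonium chloride to 2-(2-phenylhydrazinylidene)cyclopentane-1,3-dione F1. Hydrogenolysis (H2, Pd/C, HCl, MeOH) gives 2-amino-3-hydroxycyclopent-2-en-1-one hydrochloride F2. Acylation of F2 with acid 18 (EDC·HCl, HOBt, Et3N, DMF) gives (2E,4E)-N-(2-hydroxy-5-oxocyclopent-1-en-1-yl)-5-iodopenta-2,4-dienamide F3. Stille coupling of F3 with stannane 15 under the conditions of step 13 rejoins the route at 22. The fallback sets out from 15 and 18. F3 is also what 20 itself would give on ring closure, so the closure can first be tried on 20 under hotter alkoxide conditions that 21 would not survive.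

**Step 8.**
- *What may go wrong:* Facial selectivity may be poor and conversion slow. The acidic N–H is deprotonated under the basic two-phase conditions, and the anionic substrate is a weaker acceptor that can also pair with the chiral cation. Because of the remote C6′ centre the minor product is a diastereomer that crystallisation may not remove.
- *Fallback:* Catalyst control is replaced by separation. Unselective epoxidation of 12 (H2O2, LiOH, THF–H2O) gives 13 together with its (1S,6R) epoxide diastereomer F4. The two are separated by preparative chromatography on a chiral stationary phase. The fallback sets out from 12 and returns at 13.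

**Step 9.**
- *What may go wrong:* Addition may be incomplete, because the first equivalent of organolithium turns the substrate into an anion that deactivates the vinylogous ketone. The silyl triflate may ionise the ketal before it finds the hindered alkoxide.
- *Fallback:* A smaller nucleophile is used and the tin is introduced afterwards. Addition of HC≡CMgBr (with CeCl3, THF, −78 °C) to 13 gives the ethynyl carbinol F5. Silylation (Et3SiOTf, 2,6-lutidine, CH2Cl2, −78 °C) gives its triethylsilyl ether F6. Hydrostannylation (Bu3SnH, PdCl2(PPh3)2, THF) places tin at the unhindered terminus with E geometry. The fallback sets out from 13 and returns at 15.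

**Step 15.**
- *What may go wrong:* The doubly allylic tertiary C4–O bond may ionise, the oxirane may be opened by fluoride under acid, and the triene may isomerise during the time needed to hydrolyse the ketal.
- *Fallback:* The silyl group is left out, so that only a heterogeneous mild acid is needed at the end. Step 9 is run from 13 with an aqueous quench to give the free tertiary alcohol stannane F7. Stille coupling with 20 gives the hydroxy keto ester F8. Ring closure as in step 14 with one more equivalent of KN(SiMe3)2 gives the hydroxy ketal F9. Montmorillonite K10 in CH2Cl2 then hydrolyses the ketal. The fallback sets out from 13 and returns at 23.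

## Further compounds

F1 | step 14 | 2-(2-phenylhydrazinylidene)cyclopentane-1,3-dione | O=C1CCC(=O)C1=NNc1ccccc1
F2 | step 14 | 2-amino-3-hydroxycyclopent-2-en-1-one hydrochloride | NC1=C(O)CCC1=O.Cl
F3 | step 14 | (2E,4E)-N-(2-hydroxy-5-oxocyclopent-1-en-1-yl)-5-iodopenta-2,4-dienamide | O=C(/C=C/C=C/I)NC1=C(O)CCC1=O
F4 | step 8 | (2E,4E,6R)-N-[(1S,6R)-5,5-dimethoxy-2-oxo-7-oxabicyclo[4.1.0]hept-3-en-4-yl]-4,6-dimethyldeca-2,4-dienamide | CCCC[C@@H](C)/C=C(C)/C=C/C(=O)NC1=CC(=O)[C@H]2O[C@H]2C1(OC)OC
F5 | step 9 | (2E,4E,6R)-N-[(1S,5R,6R)-5-ethynyl-5-hydroxy-2,2-dimethoxy-7-oxabicyclo[4.1.0]hept-3-en-3-yl]-4,6-dimethyldeca-2,4-dienamide | CCCC[C@@H](C)/C=C(C)/C=C/C(=O)NC1=C[C@@](O)(C#C)[C@@H]2O[C@@H]2C1(OC)OC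
F6 | step 9 | (2E,4E,6R)-N-[(1S,5R,6R)-5-ethynyl-2,2-dimethoxy-5-[(triethylsilyl)oxy]-7-oxabicyclo[4.1.0]hept-3-en-3-yl]-4,6-dimethyldeca-2,4-dienamide | CCCC[C@@H](C)/C=C(C)/C=C/C(=O)NC1=C[C@@](O[Si](CC)(CC)CC)(C#C)[C@@H]2O[C@@H]2C1(OC)OC
F7 | step 15 | (2E,4E,6R)-N-[(1S,5R,6R)-5-hydroxy-2,2-dimethoxy-5-[(E)-2-(tributylstannyl)ethenyl]-7-oxabicyclo[4.1.0]hept-3-en-3-yl]-4,6-dimethyldeca-2,4-dienamide | CCCC[C@@H](C)/C=C(C)/C=C/C(=O)NC1=C[C@@](O)(/C=C/[Sn](CCCC)(CCCC)CCCC)[C@@H]2O[C@@H]2C1(OC)OC
F8 | step 15 | (2E,4E,6R)-N-[(1S,5S,6R)-5-hydroxy-2,2-dimethoxy-5-[(1E,3E,5E)-7-[(5-methoxy-2,5-dioxopentyl)amino]-7-oxohepta-1,3,5-trien-1-yl]-7-oxabicyclo[4.1.0]hept-3-en-3-yl]-4,6-dimethyldeca-2,4-dienamide | CCCC[C@@H](C)/C=C(C)/C=C/C(=O)NC1=C[C@@](O)(/C=C/C=C/C=C/C(=O)NCC(=O)CCC(=O)OC)[C@@H]2O[C@@H]2C1(OC)OC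
F9 | step 15 | (2E,4E,6R)-N-[(1S,5S,6R)-5-hydroxy-5-[(1E,3E,5E)-7-[(2-hydroxy-5-oxocyclopent-1-en-1-yl)amino]-7-oxohepta-1,3,5-trien-1-yl]-2,2-dimethoxy-7-oxabicyclo[4.1.0]hept-3-en-3-yl]-4,6-dimethyldeca-2,4-dienamide | CCCC[C@@H](C)/C=C(C)/C=C/C(=O)NC1=C[C@@](O)(/C=C/C=C/C=C/C(=O)NC2=C(O)CCC2=O)[C@@H]2O[C@@H]2C1(OC)OC
A1 | alternative 1 | endoperoxide, 2,3-dioxabicyclo[2.2.2]oct-5-ene carrying a tert-butyldimethylsilyloxy group trans to the peroxide bridge and a (triisopropylsilyl)ethynyl group on the alkene | O1O[C@@H]2C(C#C[Si](C(C)C)(C(C)C)C(C)C)=C[C@H]1[C@@H](O[Si](C)(C)C(C)(C)C)C2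
A2 | alternative 1 | tert-butyldimethylsilyl ether of enantiopure 4-[(triisopropylsilyl)ethynyl]cyclohexa-2,4-dien-1-ol | C1=C(C#C[Si](C(C)C)(C(C)C)C(C)C)C=C[C@@H](O[Si](C)(C)C(C)(C)C)C1
A3 | alternative 2 | syn-5,6-epoxy-4-hydroxy-4-[(triisopropylsilyl)ethynyl]cyclohex-2-en-1-one | C1=C[C@@](O)(C#C[Si](C(C)C)(C(C)C)C(C)C)[C@@H]2O[C@@H]2C1=O
A4 | alternative 2 | 4-hydroxy-4-[(triisopropylsilyl)ethynyl]cyclohexa-2,5-dien-1-one | O=C1C=CC(O)(C#C[Si](C(C)C)(C(C)C)C(C)C)C=C1
A5 | alternative 3 | 1,2-diol of methyl 5-O-(tert-butyldimethylsilyl)-3,4-O-isopropylideneshikimate, both new hydroxyls trans to the acetonide | COC(=O)[C@@]1(O)[C@H](O)[C@H]2OC(C)(C)O[C@H]2[C@H](O[Si](C)(C)C(C)(C)C)C1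
A6 | alternative 3 | methyl 5-O-(tert-butyldimethylsilyl)-3,4-O-isopropylideneshikimate | COC(=O)C1=C[C@H]2OC(C)(C)O[C@H]2[C@H](O[Si](C)(C)C(C)(C)C)C1
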